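**Plan**
Ring C has only three atoms that are not part of ring A: the lone carbonyl carbon C4 and the C2–C3 pair bonded to ring B. O1, C8a and C4a are a phenolic oxygen and two adjacent carbons of ring A, so cutting C4a–C4, C3–C4 and O1–C2 gives a 2-iodophenol, CO and a terminal arylalkyne.
Before these cuts the target is simplified to a flavone: the C3 hydroxyl and the C2/C3 hydrogens are removed, O5 is carried as a methyl ether and O3' as a TIPS ether.
Forward: ring A is prenylated at the carbon between its two methoxy groups and iodinated once, and the phenol is symmetric so only one iodide can form. The ring B alkyne comes from isovanillin, and Pd/CO then joins the two arenes and closes ring C, the only ring built.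
Stereochemistry: C2 is set by ligand-controlled CuH hydride delivery to the flavone, held as a silyl enol ether. C3 is set by oxygen transfer to the enol ether face anti to ring B, which gives the 2,3-trans (2R,3R) ketol.
The route ends with chelation-guided cleavage of the 5-O-methyl ether and buffered fluoride desilylation.

Key step: step 7

Assumption: the (S)-ligand in step 8 is taken to deliver hydride to the C2 face that gives the 2S enol ether. This sense of induction must be confirmed on the first run, and the equally available (R)-ligand is used if it proves opposite.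

Step 1
Reactants: 1 3,5-dimethoxyphenol
Product: 2 (3,5-dimethoxyphenoxy)triisopropylsilane
Conditions: TIPSCl, imidazole, DMF, rt
Reagents that add atoms: chlorotriisopropylsilane (TIPSCl), CC(C)[Si](Cl)(C(C)C)C(C)C
Why: Standard silyl ether protection of a phenol, with the bulky, poorly coordinating OTIPS group chosen because it neither directs lithiation to its own ortho positions nor is attacked by n-BuLi.

Step 2
Reactants: 2 (3,5-dimethoxyphenoxy)triisopropylsilane; 3 prenyl bromide
Product: 5 [3,5-dimethoxy-4-(3-methylbut-2-en-1-yl)phenoxy]triisopropylsilane, via aryllithium 4 (not isolated)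
Conditions: n-BuLi, THF, 0 °C to rt; CuBr·SMe2 (10 mol %), 3, −78 °C to rt
Reagents that add atoms: none
Why: Directed ortho-metalation takes place at the carbon flanked by both methoxy groups (cooperative 1,3-direction), and copper-assisted SN2 allylation of the aryllithium with the primary bromide keeps the prenyl chain linear.

Step 3
Reactants: 5 [3,5-dimethoxy-4-(3-methylbut-2-en-1-yl)phenoxy]triisopropylsilane
Product: 6 3,5-dimethoxy-4-(3-methylbut-2-en-1-yl)phenol
Conditions: TBAF, AcOH, THF, 0 °C to rt
Reagents that add atoms: none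
Why: Fluoride-induced cleavage of an aryl silyl ether, which leaves the methyl ethers and the alkene untouched.

Step 4
Reactants: 6 3,5-dimethoxy-4-(3-methylbut-2-en-1-yl)phenol
Product: 7 2-iodo-3,5-dimethoxy-4-(3-methylbut-2-en-1-yl)phenol
Conditions: I2 (1.0 equiv), NaHCO3, THF–H2O, 0 °C
Reagents that add atoms: iodine, II
Why: Electrophilic aromatic iodination of this phloroglucinol-type phenol under mildly basic conditions should be much faster than attack of iodine on the trisubstituted alkene, the two open ring positions are equivalent by symmetry so only one mono-iodide is possible, and one equivalent of iodine limits di-iodination.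

Step 5
Reactants: 8 isovanillin (3-hydroxy-4-methoxybenzaldehyde)
Product: 9 4-methoxy-3-(triisopropylsilyloxy)benzaldehyde
Conditions: TIPSCl, imidazole, DMF, rt
Reagents that add atoms: chlorotriisopropylsilane (TIPSCl), CC(C)[Si](Cl)(C(C)C)C(C)C
Why: Standard phenol silylation, with TIPS preferred to TBS because the group must survive K2CO3/MeOH in step 6 and hot diethylamine in step 7.

Step 6
Reactants: 9 4-methoxy-3-(triisopropylsilyloxy)benzaldehyde
Product: 10 (5-ethynyl-2-methoxyphenoxy)triisopropylsilane
Conditions: dimethyl (1-diazo-2-oxopropyl)phosphonate, K2CO3, MeOH, 0 °C to rt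
Reagents that add atoms: dimethyl (1-diazo-2-oxopropyl)phosphonate (Ohira–Bestmann reagent), COP(=O)(OC)C(=[N+]=[N-])C(C)=O
Why: Seyferth–Gilbert homologation in its Ohira–Bestmann form, in which methanolysis frees the diazomethylphosphonate anion, this olefinates the aldehyde, and loss of N2 with a 1,2-hydride shift gives the terminal alkyne.

Step 7
Reactants: 7 2-iodo-3,5-dimethoxy-4-(3-methylbut-2-en-1-yl)phenol; 10 (5-ethynyl-2-methoxyphenoxy)triisopropylsilane; 11 carbon monoxide
Product: 14 5,7-dimethoxy-2-[4-methoxy-3-(triisopropylsilyloxy)phenyl]-6-(3-methylbut-2-en-1-yl)-4H-chromen-4-one, via ynone 12 (not isolated), via enaminone 13 (not isolated)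
Conditions: PdCl2(dppf) (5 mol %), CO (20 bar), 10 (1.5 equiv), Et2NH, 120 °C, autoclave, no copper salt
Reagents that add atoms: none
Why: Zerovalent palladium formed in situ adds oxidatively to the C–I bond of 7, CO inserts to give the aroyl complex of divalent palladium, and the amine-deprotonated alkyne 10 replaces iodide so that reductive elimination completes C4a–C4 and C3–C4 in ynone 12. The closest known reaction type is the carbonylative Sonogashira-type annulation of ortho-iodophenols with terminal alkynes, an established flavone synthesis. Diethylamine adds to C2 of 12 to give enaminone 13, and the ortho phenol then displaces the amine by addition–elimination, so ring C closes through O1–C2 in a net 6-endo-dig sense rather than by 5-exo-dig attack at C3, which would give an aurone. No stereocentre is formed. The step needs CO uptake to outrun direct alkynylation, amide formation and reductive loss of iodine, which the copper-free medium, the CO pressure and the fast migratory insertion of an electron-rich, doubly ortho-flanked aryl–palladium bond should favour. The prenyl alkene sits meta to the acyl–palladium carbon and cannot reach it.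

Step 8
Reactants: 14 5,7-dimethoxy-2-[4-methoxy-3-(triisopropylsilyloxy)phenyl]-6-(3-methylbut-2-en-1-yl)-4H-chromen-4-one
Product: 15 (2S)-4-[dimethyl(phenyl)silyloxy]-5,7-dimethoxy-2-[4-methoxy-3-(triisopropylsilyloxy)phenyl]-6-(3-methylbut-2-en-1-yl)-2H-chromene
Conditions: Cu(OAc)2 (5 mol %), (S)-DTBM-SEGPHOS (5.5 mol %), PhMe2SiH (2 equiv), toluene, 0 °C to rt, no proton source; filtration through Et3N-deactivated silica, dark
Reagents that add atoms: dimethylphenylsilane, C[SiH](C)c1ccccc1
Why: Ligated CuH asymmetric conjugate reduction (1,4-hydrosilylation), established for β,β-disubstituted cyclic enones and 2-substituted chromones, delivers hydride to one face of C2 under control of the C2-symmetric bisphosphine, and without a proton source the copper enolate is silylated by the silane, so C2 (S here, the same spatial sense as 2R in the target) is held in an enol ether that can neither ring-open nor be over-reduced, while the isolated prenyl alkene is inert to CuH.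

Step 9
Reactants: 15 (2S)-4-[dimethyl(phenyl)silyloxy]-5,7-dimethoxy-2-[4-methoxy-3-(triisopropylsilyloxy)phenyl]-6-(3-methylbut-2-en-1-yl)-2H-chromene
Product: 17 (2R,3R)-3-hydroxy-5,7-dimethoxy-2-[4-methoxy-3-(triisopropylsilyloxy)phenyl]-6-(3-methylbut-2-en-1-yl)chroman-4-one, via 3-silyloxy ketone 16 (not isolated)
Conditions: 2-(phenylsulfonyl)-3-phenyloxaziridine (1.5 equiv), CH2Cl2, 0 °C to rt, dark; then aq. citric acid, THF, rt
Reagents that add atoms: 2-(phenylsulfonyl)-3-phenyloxaziridine, O=S(=O)(c1ccccc1)N1OC1c1ccccc1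
Why: Rubottom-type oxidation of a silyl enol ether with an N-sulfonyloxaziridine, in which the neutral, weakly electrophilic oxidant should pick the very electron-rich enol ether over the prenyl alkene and transfer oxygen to C3 on the face anti to the C2 aryl group, giving after silyl migration and mild hydrolysis the 2,3-trans (2R,3R) ketol, which is also the more stable diequatorial isomer.

Step 10
Reactants: 17 (2R,3R)-3-hydroxy-5,7-dimethoxy-2-[4-methoxy-3-(triisopropylsilyloxy)phenyl]-6-(3-methylbut-2-en-1-yl)chroman-4-one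
Product: 18 (2R,3R)-3,5-dihydroxy-7-methoxy-2-[4-methoxy-3-(triisopropylsilyloxy)phenyl]-6-(3-methylbut-2-en-1-yl)chroman-4-one
Conditions: MgI2·OEt2 (4 equiv), THF, 50 °C; aq. NH4Cl/Na2S2O3 work-up
Reagents that add atoms: none
Why: Chelation-directed aryl methyl ether cleavage, in which magnesium binds the C4 carbonyl and the peri 5-methoxy oxygen and iodide removes that methyl group by SN2, while the 7- and 4'-methyl ethers lack such a chelate and this mild Lewis acid is known to demethylate 5-methoxy prenylflavanones without cyclising the prenyl chain.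

Step 11
Reactants: 18 (2R,3R)-3,5-dihydroxy-7-methoxy-2-[4-methoxy-3-(triisopropylsilyloxy)phenyl]-6-(3-methylbut-2-en-1-yl)chroman-4-one
Product: 19 (2R,3R)-3,5-dihydroxy-2-(3-hydroxy-4-methoxyphenyl)-7-methoxy-6-(3-methylbut-2-en-1-yl)chroman-4-one (target)
Conditions: TBAF, AcOH (1:1), THF, 0 °C
Reagents that add atoms: none
Why: Buffered fluoride cleavage of the aryl TIPS ether, with acetic acid keeping the medium non-basic so that the ketol should not epimerise, ring-open or autoxidise to the flavonol.

**Compound list**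
1 | 3,5-dimethoxyphenol | COc1cc(O)cc(OC)c1 | starting material
2 | (3,5-dimethoxyphenoxy)triisopropylsilane | COc1cc(OC)cc(O[Si](C(C)C)(C(C)C)C(C)C)c1 | intermediate
3 | prenyl bromide (1-bromo-3-methylbut-2-ene) | CC(C)=CCBr | starting material
4 | 2,6-dimethoxy-4-(triisopropylsilyloxy)phenyllithium | [Li]c1c(OC)cc(O[Si](C(C)C)(C(C)C)C(C)C)cc1OC | intermediate
5 | [3,5-dimethoxy-4-(3-methylbut-2-en-1-yl)phenoxy]triisopropylsilane | COc1cc(O[Si](C(C)C)(C(C)C)C(C)C)cc(OC)c1CC=C(C)C | intermediate
6 | 3,5-dimethoxy-4-(3-methylbut-2-en-1-yl)phenol | COc1cc(O)cc(OC)c1CC=C(C)C | intermediate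
7 | 2-iodo-3,5-dimethoxy-4-(3-methylbut-2-en-1-yl)phenol | COc1cc(O)c(I)c(OC)c1CC=C(C)C | intermediate
8 | isovanillin | COc1ccc(C=O)cc1O | starting material
9 | 4-methoxy-3-(triisopropylsilyloxy)benzaldehyde | COc1ccc(C=O)cc1O[Si](C(C)C)(C(C)C)C(C)C | intermediate
10 | (5-ethynyl-2-methoxyphenoxy)triisopropylsilane | C#Cc1ccc(OC)c(O[Si](C(C)C)(C(C)C)C(C)C)c1 | intermediate
11 | carbon monoxide | [C-]#[O+] | starting material
12 | 1-[6-hydroxy-2,4-dimethoxy-3-(3-methylbut-2-en-1-yl)phenyl]-3-[4-methoxy-3-(triisopropylsilyloxy)phenyl]prop-2-yn-1-one | COc1ccc(C#CC(=O)c2c(O)cc(OC)c(CC=C(C)C)c2OC)cc1O[Si](C(C)C)(C(C)C)C(C)C | intermediate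
13 | (E)-3-(diethylamino)-1-[6-hydroxy-2,4-dimethoxy-3-(3-methylbut-2-en-1-yl)phenyl]-3-[4-methoxy-3-(triisopropylsilyloxy)phenyl]prop-2-en-1-one | CCN(CC)/C(=C/C(=O)c1c(O)cc(OC)c(CC=C(C)C)c1OC)c1ccc(OC)c(O[Si](C(C)C)(C(C)C)C(C)C)c1 | intermediate
14 | 5,7-dimethoxy-2-[4-methoxy-3-(triisopropylsilyloxy)phenyl]-6-(3-methylbut-2-en-1-yl)-4H-chromen-4-one | COc1ccc(-c2cc(=O)c3c(OC)c(CC=C(C)C)c(OC)cc3o2)cc1O[Si](C(C)C)(C(C)C)C(C)C | intermediate
15 | (2S)-4-[dimethyl(phenyl)silyloxy]-5,7-dimethoxy-2-[4-methoxy-3-(triisopropylsilyloxy)phenyl]-6-(3-methylbut-2-en-1-yl)-2H-chromene | COc1ccc([C@H]2Oc3cc(OC)c(CC=C(C)C)c(OC)c3C(O[Si](C)(C)c3ccccc3)=C2)cc1O[Si](C(C)C)(C(C)C)C(C)C | intermediate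
16 | (2R,3R)-3-[dimethyl(phenyl)silyloxy]-5,7-dimethoxy-2-[4-methoxy-3-(triisopropylsilyloxy)phenyl]-6-(3-methylbut-2-en-1-yl)chroman-4-one | COc1ccc([C@H]2Oc3cc(OC)c(CC=C(C)C)c(OC)c3C(=O)[C@@H]2O[Si](C)(C)c2ccccc2)cc1O[Si](C(C)C)(C(C)C)C(C)C | intermediate
17 | (2R,3R)-3-hydroxy-5,7-dimethoxy-2-[4-methoxy-3-(triisopropylsilyloxy)phenyl]-6-(3-methylbut-2-en-1-yl)chroman-4-one | COc1ccc([C@H]2Oc3cc(OC)c(CC=C(C)C)c(OC)c3C(=O)[C@@H]2O)cc1O[Si](C(C)C)(C(C)C)C(C)C | intermediate
18 | (2R,3R)-3,5-dihydroxy-7-methoxy-2-[4-methoxy-3-(triisopropylsilyloxy)phenyl]-6-(3-methylbut-2-en-1-yl)chroman-4-one | COc1ccc([C@H]2Oc3cc(OC)c(CC=C(C)C)c(O)c3C(=O)[C@@H]2O)cc1O[Si](C(C)C)(C(C)C)C(C)C | intermediate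
19 | (2R,3R)-3,5-dihydroxy-2-(3-hydroxy-4-methoxyphenyl)-7-methoxy-6-(3-methylbut-2-en-1-yl)chroman-4-one | COc1ccc([C@H]2Oc3cc(OC)c(CC=C(C)C)c(O)c3C(=O)[C@@H]2O)cc1O | target

**Step count**
Total: 11 steps. Longest linear sequence: 9 steps (steps 1–4 and 7–11). The ring B branch (steps 5 and 6) joins at step 7.

**Steps most likely to fail**

Step 8. Hydride transfer to C2 may be slow, because the enone is a vinylogous ester further deactivated by the ring A donors and carries an electron-rich 2-aryl group. Face discrimination may also be incomplete, and the enol ether may hydrolyse while copper is removed. The fallback replaces asymmetric reduction by kinetic resolution and sets out from 14. The more reactive achiral catalyst Cu(OAc)2/1,2-bis(diphenylphosphino)benzene with PMHS and t-BuOH in toluene reduces 14 to the racemic flavanone F1. Asymmetric transfer hydrogenation with RuCl(p-cymene)[(R,R)-TsDPEN] in HCO2H/Et3N, a known kinetic resolution of flavanones, is stopped near half conversion. This leaves the (2S)-flavanone F2, while the 2R ketone is consumed as the cis-(2R,4R)-flavan-4-ol F3, which is removed by chromatography. Soft enolisation of F2 with PhMe2SiCl, NaI and Et3N in MeCN at 0 °C rejoins the route at 15.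

Step 7. Oxidative addition into the flanked, electron-rich C–I bond may lag. Alkynylation without CO uptake, capture of the acyl complex by the amine, reductive loss of iodine or 5-exo closure may then compete. The fallback brings in the C4 carbon by polar chemistry instead of CO gas and sets out from 7 and 10. Alkyne 10 is deprotonated with n-BuLi in THF at −78 °C to the lithium acetylide F4, which is acylated with N-methoxy-N-methylcarbamoyl chloride to give the Weinreb propiolamide F5. Iodophenol 7 is deprotonated with MeMgCl in the presence of LiCl and then undergoes iodine–magnesium exchange with i-PrMgCl to give the magnesiated phenolate F6. F6 adds to F5 and gives ynone 12 on work-up. Warming 12 in Et2NH closes ring C by way of 13 and rejoins the route at 14.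

Step 10. The freed O5 may close onto the neighbouring prenyl chain under Lewis acid. Iodide may strip the C3 oxygen from the activated ketol, or prolonged warming may erode C2/C3. The fallback moves the ether cleavage ahead of both stereocentres and sets out from 14. MgI2·OEt2 in THF gives the 5-hydroxyflavone F7, and TBSOTf/2,6-lutidine in CH2Cl2 gives the 5-O-TBS flavone F8. The conditions of step 8 then give the (2S)-silyl enol ether F9, and the oxaziridine of step 9, without the acid treatment, gives the (2R,3R)-trisilyl ketol F10. A single buffered TBAF/AcOH treatment removes all three silyl groups and arrives at 19.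

**Further compounds**
F1 | step 8 | rac-5,7-dimethoxy-2-[4-methoxy-3-(triisopropylsilyloxy)phenyl]-6-(3-methylbut-2-en-1-yl)chroman-4-one | COc1ccc(C2CC(=O)c3c(OC)c(CC=C(C)C)c(OC)cc3O2)cc1O[Si](C(C)C)(C(C)C)C(C)C
F2 | step 8 | (2S)-5,7-dimethoxy-2-[4-methoxy-3-(triisopropylsilyloxy)phenyl]-6-(3-methylbut-2-en-1-yl)chroman-4-one | COc1ccc([C@H]2Oc3cc(OC)c(CC=C(C)C)c(OC)c3C(=O)C2)cc1O[Si](C(C)C)(C(C)C)C(C)C
F3 | step 8 | (2R,4R)-5,7-dimethoxy-2-[4-methoxy-3-(triisopropylsilyloxy)phenyl]-6-(3-methylbut-2-en-1-yl)chroman-4-ol | COc1ccc([C@@H]2Oc3cc(OC)c(CC=C(C)C)c(OC)c3[C@H](O)C2)cc1O[Si](C(C)C)(C(C)C)C(C)C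
F4 | step 7 | lithium [4-methoxy-3-(triisopropylsilyloxy)phenyl]acetylide | [Li]C#Cc1ccc(OC)c(O[Si](C(C)C)(C(C)C)C(C)C)c1
F5 | step 7 | N-methoxy-N-methyl-3-[4-methoxy-3-(triisopropylsilyloxy)phenyl]prop-2-ynamide | CON(C)C(=O)C#Cc1ccc(OC)c(O[Si](C(C)C)(C(C)C)C(C)C)c1
F6 | step 7 | chloromagnesium 2-(chloromagnesio)-3,5-dimethoxy-4-(3-methylbut-2-en-1-yl)phenolate | COc1cc(O[Mg]Cl)c([Mg]Cl)c(OC)c1CC=C(C)C
F7 | step 10 | 5-hydroxy-7-methoxy-2-[4-methoxy-3-(triisopropylsilyloxy)phenyl]-6-(3-methylbut-2-en-1-yl)-4H-chromen-4-one | COc1ccc(-c2cc(=O)c3c(O)c(CC=C(C)C)c(OC)cc3o2)cc1O[Si](C(C)C)(C(C)C)C(C)C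
F8 | step 10 | 5-(tert-butyldimethylsilyloxy)-7-methoxy-2-[4-methoxy-3-(triisopropylsilyloxy)phenyl]-6-(3-methylbut-2-en-1-yl)-4H-chromen-4-one | COc1ccc(-c2cc(=O)c3c(O[Si](C)(C)C(C)(C)C)c(CC=C(C)C)c(OC)cc3o2)cc1O[Si](C(C)C)(C(C)C)C(C)C
F9 | step 10 | (2S)-5-(tert-butyldimethylsilyloxy)-4-[dimethyl(phenyl)silyloxy]-7-methoxy-2-[4-methoxy-3-(triisopropylsilyloxy)phenyl]-6-(3-methylbut-2-en-1-yl)-2H-chromene | COc1ccc([C@H]2Oc3cc(OC)c(CC=C(C)C)c(O[Si](C)(C)C(C)(C)C)c3C(O[Si](C)(C)c3ccccc3)=C2)cc1O[Si](C(C)C)(C(C)C)C(C)C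
F10 | step 10 | (2R,3R)-5-(tert-butyldimethylsilyloxy)-3-[dimethyl(phenyl)silyloxy]-7-methoxy-2-[4-methoxy-3-(triisopropylsilyloxy)phenyl]-6-(3-methylbut-2-en-1-yl)chroman-4-one | COc1ccc([C@H]2Oc3cc(OC)c(CC=C(C)C)c(O[Si](C)(C)C(C)(C)C)c3C(=O)[C@@H]2O[Si](C)(C)c2ccccc2)cc1O[Si](C(C)C)(C(C)C)C(C)C
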